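**Retrosynthetic overview**
- Feature: in ring A (the monobrominated ring, carbons numbered 1 to 6) carbon 1 bears OH, carbon 2 the ether oxygen and carbon 4 bromine, and carbons 3, 5 and 6 are CH. Carbon 4 lies para to carbon 1 and between carbons 3 and 5, so it can be removed as a CBr unit. What remains is a cyclopentene (carbons 1, 2, 3, 5, 6) whose alkene joins carbons 3 and 5, opposite the two oxygenated carbons.
- Last disconnections: O-demethylation of ring B; the arene ring A from a 6,6-dibromobicyclo[3.1.0]hexan-3-one by enolisation, cyclopropane opening and loss of HBr.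
- Key disconnection: the 3–4 and 4–5 bonds of ring A, by addition of dibromocarbene to the silyl ether of trans-2-aryloxycyclopent-3-en-1-ol.
- The ether bond at ring A carbon 2 is made at an sp3 carbon by SN2 opening of cyclopentadiene monoepoxide with 2,3,5-tribromo-6-methoxyphenoxide. That phenol comes from 2,4,5-tribromophenol by ortho-formylation, O-methylation and Baeyer–Villiger oxidation.
- Ring order: ring B is bought intact; epoxide (step 4), cyclopropane (step 7), six-membered ring A (step 10).

Key step: step 7

Assumption: cyclopentadiene is used as the monomer, freshly distilled from its commercial dimer; the target is achiral, so all chiral intermediates are racemic and one enantiomer is drawn.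

**Route**

Step 1
Reactants: 1 2,4,5-tribromophenol
Product: 3 3,5,6-tribromo-2-hydroxybenzaldehyde, via salicyl alcohol 2 (not isolated)
Conditions: MgCl2, Et3N, (CH2O)n, MeCN, reflux; then 1 M HCl
Reagents that add atoms: formaldehyde from paraformaldehyde (C=O)
Why: Magnesium-mediated ortho-formylation (Casnati–Skattebøl): the chloromagnesium phenoxide directs formaldehyde to the only free ortho carbon (the para carbon carries bromine), and a second formaldehyde oxidises the benzylic alkoxide of 2 to the aldehyde by Oppenauer-type hydride transfer.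

Step 2
Reactants: 3 3,5,6-tribromo-2-hydroxybenzaldehyde
Product: 4 3,5,6-tribromo-2-methoxybenzaldehyde
Conditions: MeI, K2CO3, DMF, rt
Reagents that add atoms: iodomethane (CI)
Why: Williamson O-methylation of the acidic salicylaldehyde hydroxyl by SN2 on iodomethane; the aldehyde and the aryl bromides are inert.

Step 3
Reactants: 4 3,5,6-tribromo-2-methoxybenzaldehyde
Product: 6 2,3,5-tribromo-6-methoxyphenol, via aryl formate 5 (not isolated)
Conditions: mCPBA, CH2Cl2, rt; aq Na2SO3/NaHCO3 wash; then K2CO3 (cat.), MeOH, rt
Reagents that add atoms: 3-chloroperoxybenzoic acid (OOC(=O)c1cccc(Cl)c1)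
Why: Baeyer–Villiger (Dakin-type) oxidation: in the Criegee adduct of the di-ortho-substituted aldehyde the aryl group, helped by the ortho methoxy donor, should migrate in preference to hydride, and the activated formate 5 is cleaved by base-catalysed transesterification with methanol.

Step 4
Reactants: 7 cyclopenta-1,3-diene
Product: 8 6-oxabicyclo[3.1.0]hex-2-ene (cyclopentadiene monoepoxide), racemic
Conditions: AcOOH (40% in AcOH), Na2CO3, NaOAc (cat.), CH2Cl2, 0 °C to rt
Reagents that add atoms: peracetic acid (CC(=O)OO)
Why: Prilezhaev epoxidation of one double bond of the electron-rich diene under carbonate buffering, which protects the acid-labile vinyl epoxide; the remaining alkene is deactivated by the allylic oxygen, and the ring fusion can only be cis.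

Step 5
Reactants: 6 2,3,5-tribromo-6-methoxyphenol; 8 6-oxabicyclo[3.1.0]hex-2-ene (in excess)
Product: 9 (1RS,2RS)-2-(2,3,5-tribromo-6-methoxyphenoxy)cyclopent-3-en-1-ol (trans)
Conditions: Cs2CO3 (1.0 equiv), DMF, 50 °C, sealed vessel
Reagents that add atoms: none
Why: Base-mediated SN2 opening of the vinyl epoxide by the phenoxide at the allylic carbon, which the adjacent π bond activates; backside attack sets the trans relation of the aryloxy group (ring A carbon 2) and the hydroxyl (ring A carbon 1), and the carbonate is regenerated when the alkoxide is protonated.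

Step 6
Reactants: 9 (1RS,2RS)-2-(2,3,5-tribromo-6-methoxyphenoxy)cyclopent-3-en-1-ol
Product: 10 tert-butyldimethylsilyl ether of 9 (trans, racemic)
Conditions: TBSCl, imidazole, DMF, rt
Reagents that add atoms: tert-butyldimethylsilyl chloride (CC(C)(C)[Si](C)(C)Cl)
Why: Imidazole-promoted silylation (Corey conditions) of the secondary alcohol, which masks the O–H bond that a dihalocarbene would otherwise attack; no stereocentre is touched.

Step 7
Reactants: 10 tert-butyldimethylsilyl ether of 9; 11 bromoform
Product: 12 6,6-dibromo-3-(tert-butyldimethylsilyloxy)-2-(2,3,5-tribromo-6-methoxyphenoxy)bicyclo[3.1.0]hexane (racemic; O-aryl and O-silyl trans; CBr2 bridge on the face opposite the aryloxy group)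
Conditions: CHBr3 (excess), 50% aq NaOH, BnEt3NCl (cat.), CH2Cl2, 0 °C to rt, vigorous stirring
Reagents that add atoms: bromoform (BrC(Br)Br)
Why: Hydroxide deprotonates bromoform at the phase boundary, the tribromomethyl anion loses bromide, and the singlet dibromocarbene adds to the double bond between ring A carbons 3 and 5 of 10 in a concerted, stereospecific [2+1] cycloaddition that forms the 3–4 and 4–5 bonds of ring A together. The closest known reaction type is the Makosza phase-transfer dibromocyclopropanation of a cyclopentene, the first half of a Doering–Hoffmann one-carbon ring expansion. The cyclopropane is closed by this intermolecular cheletropic addition across a cis ring alkene, so the five/three ring fusion can only be cis. The new stereocentres at ring A carbons 3 and 5 are set relative to carbon 2 by approach of the carbene to the face away from the bulky allylic aryloxy group; both are erased in step 10, so a minor syn adduct would converge on the same arene. The only selectivity required is chemoselectivity for the single alkene, which the silyl cap on the alcohol, the electron-poor ring B and the base-stable aryl bromides and methyl ether should secure. The adduct is kept at or below room temperature because ionisation of the endo bromide opens such cyclopropanes on heating, although the allylic bromide so formed would still lead to 16 through steps 8 to 10.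

Step 8
Reactants: 12 silyl-protected dibromocyclopropane
Product: 13 6,6-dibromo-2-(2,3,5-tribromo-6-methoxyphenoxy)bicyclo[3.1.0]hexan-3-ol (racemic, same relative configuration)
Conditions: HF·pyridine, THF, 0 °C to rt
Reagents that add atoms: none
Why: Fluoride-driven cleavage of the Si–O bond (formation of the strong Si–F bond) under mildly acidic conditions that leave the dibromocyclopropane, the methyl ether and the aryl bromides untouched.

Step 9
Reactants: 13 bicyclic alcohol
Product: 14 6,6-dibromo-2-(2,3,5-tribromo-6-methoxyphenoxy)bicyclo[3.1.0]hexan-3-one (racemic; aryloxy group opposite the CBr2 bridge)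
Conditions: Dess–Martin periodinane, CH2Cl2, 0 °C to rt; filtration through a short silica pad
Reagents that add atoms: none
Why: Dess–Martin oxidation of the secondary alcohol under non-basic conditions, so that the ketone is not enolised before the next step.

Step 10
Reactants: 14 bicyclic ketone
Product: 16 4-bromo-2-(2,3,5-tribromo-6-methoxyphenoxy)phenol, via cyclohexa-2,4-dienone 15 (not isolated)
Conditions: Et3N, MeCN, rt to 50 °C; then 1 M HCl
Reagents that add atoms: none
Why: Base-induced dehydrobrominative ring expansion of a gem-dibromocyclopropyl ketone: enolisation toward ring A carbon 2 assists departure of the endo bromide from carbon 4 with disrotatory opening of the bond between carbons 3 and 5 (cyclopropyl-to-allyl electrocyclic opening), and dienone 15 tautomerises to the phenol with the remaining bromine on carbon 4, para to carbon 1; enolisation toward carbon 6 leads to the same arene.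

Step 11
Reactants: 16 4-bromo-2-(2,3,5-tribromo-6-methoxyphenoxy)phenol
Product: 17 3,4,6-tribromo-2-(5-bromo-2-hydroxyphenoxy)phenol (target)
Conditions: BBr3, CH2Cl2, −78 to 0 °C; then H2O
Reagents that add atoms: none
Why: Lewis-acid ether cleavage: BBr3 coordinates the methoxy oxygen and bromide attacks the methyl group by SN2, while the diaryl ether offers no sp3 carbon and the aryl bromides are inert; hydrolysis of the aryl borates frees both phenols.

**Compound list**
1 | 2,4,5-tribromophenol | Oc1cc(Br)c(Br)cc1Br | starting material
2 | 3,4,6-tribromo-2-(hydroxymethyl)phenol (present as its magnesium alkoxide, not isolated) | Oc1c(CO)c(Br)c(Br)cc1Br | intermediate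
3 | 3,5,6-tribromo-2-hydroxybenzaldehyde | O=Cc1c(O)c(Br)cc(Br)c1Br | intermediate
4 | 3,5,6-tribromo-2-methoxybenzaldehyde | O=Cc1c(OC)c(Br)cc(Br)c1Br | intermediate
5 | 2,3,5-tribromo-6-methoxyphenyl formate (not isolated) | O=COc1c(OC)c(Br)cc(Br)c1Br | intermediate
6 | 2,3,5-tribromo-6-methoxyphenol | Oc1c(OC)c(Br)cc(Br)c1Br | intermediate
7 | cyclopenta-1,3-diene | C1=CCC=C1 | starting material
8 | 6-oxabicyclo[3.1.0]hex-2-ene (cis-fused, racemic) | C1=C[C@H]2O[C@H]2C1 | intermediate
9 | (1RS,2RS)-2-(2,3,5-tribromo-6-methoxyphenoxy)cyclopent-3-en-1-ol (trans, racemic) | O[C@H]1CC=C[C@@H]1Oc1c(OC)c(Br)cc(Br)c1Br | intermediate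
10 | tert-butyldimethyl{[(1RS,2RS)-2-(2,3,5-tribromo-6-methoxyphenoxy)cyclopent-3-en-1-yl]oxy}silane (trans, racemic) | CC(C)(C)[Si](C)(C)O[C@H]1CC=C[C@@H]1Oc1c(OC)c(Br)cc(Br)c1Br | intermediate
11 | bromoform (tribromomethane) | BrC(Br)Br | starting material
12 | 6,6-dibromo-3-(tert-butyldimethylsilyloxy)-2-(2,3,5-tribromo-6-methoxyphenoxy)bicyclo[3.1.0]hexane (racemic; aryloxy and silyloxy groups trans; CBr2 bridge opposite the aryloxy group) | CC(C)(C)[Si](C)(C)O[C@H]1C[C@@H]2[C@@H](C2(Br)Br)[C@@H]1Oc1c(OC)c(Br)cc(Br)c1Br | intermediate
13 | 6,6-dibromo-2-(2,3,5-tribromo-6-methoxyphenoxy)bicyclo[3.1.0]hexan-3-ol (racemic, same relative configuration as 12) | O[C@H]1C[C@@H]2[C@@H](C2(Br)Br)[C@@H]1Oc1c(OC)c(Br)cc(Br)c1Br | intermediate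
14 | 6,6-dibromo-2-(2,3,5-tribromo-6-methoxyphenoxy)bicyclo[3.1.0]hexan-3-one (racemic; aryloxy group opposite the CBr2 bridge) | O=C1C[C@@H]2[C@@H](C2(Br)Br)[C@@H]1Oc1c(OC)c(Br)cc(Br)c1Br | intermediate
15 | 4-bromo-2-(2,3,5-tribromo-6-methoxyphenoxy)cyclohexa-2,4-dien-1-one (not isolated) | O=C1CC=C(Br)C=C1Oc1c(OC)c(Br)cc(Br)c1Br | intermediate
16 | 4-bromo-2-(2,3,5-tribromo-6-methoxyphenoxy)phenol | Oc1ccc(Br)cc1Oc1c(OC)c(Br)cc(Br)c1Br | intermediate
17 | 3,4,6-tribromo-2-(5-bromo-2-hydroxyphenoxy)phenol | Oc1ccc(Br)cc1Oc1c(O)c(Br)cc(Br)c1Br | target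

**Step count**
Total: 11 steps. Longest linear sequence: 10 steps (from 1 through steps 1–3 and 5–11); step 4 is a one-step side branch.

**Steps most likely to fail**

Step 5. The hindered, weakly nucleophilic phenoxide may attack the alkene terminus (SN2′, giving the 1,4-adduct) or the non-allylic epoxide carbon, or the volatile epoxide may decay before it is consumed. Fallback: the ether bond is made by Mitsunobu inversion instead of epoxide opening. The fallback sets out from 6 and commercial cyclopent-2-en-1-one F1. Acetoxylation of the α′-carbon with Mn(OAc)3 in refluxing benzene should give 2-oxocyclopent-3-en-1-yl acetate F2. Luche reduction (NaBH4, CeCl3·7H2O, MeOH, −78 °C) should give cis-2-hydroxycyclopent-3-en-1-yl acetate F3. Mitsunobu coupling of its allylic alcohol with 6 (PPh3, DIAD, THF, 0 °C to rt) should give trans-2-(2,3,5-tribromo-6-methoxyphenoxy)cyclopent-3-en-1-yl acetate F4 with inversion. Methanolysis (K2CO3, MeOH) comes back to the route at 9. The relative configuration is of no consequence because both stereocentres vanish in step 10.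

Step 7. The electrophilic carbene may add only slowly to an alkene that is inductively deactivated and shielded by the allylic aryloxy group, so that carbene hydrolysis or C–H insertion take over. Fallback: ring A is taken as a ready-made arene and the ether bond is formed by nucleophilic aromatic substitution. It sets out from 6. Substitution of fluoride in 4-bromo-2-fluoro-1-nitrobenzene F5 (K2CO3, DMF, 80 °C) should give 4-bromo-2-(2,3,5-tribromo-6-methoxyphenoxy)-1-nitrobenzene F6. Reduction with Fe and NH4Cl in aqueous ethanol should give 4-bromo-2-(2,3,5-tribromo-6-methoxyphenoxy)aniline F7 without loss of bromine. Diazotisation (NaNO2, H2SO4, AcOH, 0 °C) gives 4-bromo-2-(2,3,5-tribromo-6-methoxyphenoxy)benzenediazonium hydrogen sulfate F8, and its hydrolysis (Cu2O, Cu(NO3)2, H2O, rt) comes back to the route at 16.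

Step 1. C–C bond formation at the only free ortho carbon may be sluggish, because three bromines deactivate the ring and one of them flanks the site; the phenol would then be recovered or lost to methylene-bridged by-products. Fallback: the ortho oxygen is introduced through iodination and iodine–magnesium exchange instead of formylation and Baeyer–Villiger oxidation. It sets out from 1. Iodination of the free ortho carbon (N-iodosuccinimide, TsOH cat., MeCN, rt) should give 3,4,6-tribromo-2-iodophenol F9, and methylation (MeI, K2CO3, DMF) 3,4,6-tribromo-2-iodoanisole F10. Selective iodine–magnesium exchange (iPrMgCl·LiCl, THF, −40 °C) should give (2,3,5-tribromo-6-methoxyphenyl)magnesium chloride F11, which B(OMe)3 converts into dimethyl (2,3,5-tribromo-6-methoxyphenyl)boronate F12. Oxidation (H2O2, NaOH, 0 °C) comes back to the route at 6, replacing steps 1 to 3.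

Further compounds
F1 | step 5 | cyclopent-2-en-1-one (commercial) | O=C1CCC=C1
F2 | step 5 | 2-oxocyclopent-3-en-1-yl acetate (racemic) | CC(=O)O[C@H]1CC=CC1=O
F3 | step 5 | cis-2-hydroxycyclopent-3-en-1-yl acetate (racemic) | CC(=O)O[C@H]1CC=C[C@H]1O
F4 | step 5 | trans-2-(2,3,5-tribromo-6-methoxyphenoxy)cyclopent-3-en-1-yl acetate (racemic) | CC(=O)O[C@H]1CC=C[C@@H]1Oc1c(OC)c(Br)cc(Br)c1Br
F5 | step 7 | 4-bromo-2-fluoro-1-nitrobenzene (commercial) | [O-][N+](=O)c1ccc(Br)cc1F
F6 | step 7 | 4-bromo-2-(2,3,5-tribromo-6-methoxyphenoxy)-1-nitrobenzene | [O-][N+](=O)c1ccc(Br)cc1Oc1c(OC)c(Br)cc(Br)c1Br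
F7 | step 7 | 4-bromo-2-(2,3,5-tribromo-6-methoxyphenoxy)aniline | Nc1ccc(Br)cc1Oc1c(OC)c(Br)cc(Br)c1Br
F8 | step 7 | 4-bromo-2-(2,3,5-tribromo-6-methoxyphenoxy)benzenediazonium hydrogen sulfate | N#[N+]c1ccc(Br)cc1Oc1c(OC)c(Br)cc(Br)c1Br.OS(=O)(=O)[O-]
F9 | step 1 | 3,4,6-tribromo-2-iodophenol | Oc1c(I)c(Br)c(Br)cc1Br
F10 | step 1 | 3,4,6-tribromo-2-iodoanisole | COc1c(I)c(Br)c(Br)cc1Br
F11 | step 1 | (2,3,5-tribromo-6-methoxyphenyl)magnesium chloride | COc1c([Mg]Cl)c(Br)c(Br)cc1Br
F12 | step 1 | dimethyl (2,3,5-tribromo-6-methoxyphenyl)boronate | COB(OC)c1c(OC)c(Br)cc(Br)c1Br
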